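(Readings and results were computed from invented constants; noise was put on by code.)

The birch and cedar runs, with 2.7 equiv and 6 equiv of solid reagent, stand at 64.3% and 65.0% of starting material after 8.00 h, so the extra solid bought no visible speed and the solid in the two new flasks should be left as charged.

common to all: starting material 0.18 M; second reagent 1.05 equiv; gas 22 mM (held)

| charge | solid reagent | remark | time |
|---|---|---|---|
| birch | 2.7 equiv | run made earlier |  |
| cedar | 6 equiv | run made earlier |  |
| midnight | 4.00 equiv |  | 12 h |
| dusk | 4.00 equiv |  | 20 h |

| run | time / h | starting material / % | side product / % | intermediate B / % | target / % | intermediate A / % |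
|---|---|---|---|---|---|---|
| birch | 2.00 | 87.8 | 11.8 | 0.4 | 0.2 | 0 |
| birch | 4.00 | 78.5 | 20.9 | 0 | 0 | 0.1 |
| birch | 5.00 | 74.7 | 25.2 | 0 | 0.4 | 0.6 |
| birch | 8.00 | 64.3 | 34.9 | 0.1 | 0 | 0.9 |
| cedar | 0.833 | 94.8 | 4.8 | 0 | 0 | 0 |
| cedar | 2.50 | 85.4 | 14.4 | 0 | 0 | 0 |
| cedar | 5.00 | 74.3 | 25.4 | 0.3 | 0 | 0.3 |
| cedar | 8.00 | 65.0 | 34.6 | 0.2 | 0 | 0.8 |

(scatter of a reading: 0.3 percentage points)

- as a solid, counted per litre of solution: solid reagent
- the numbers in the tables scatter with a standard deviation of 0.3 percentage points
- at the start none of the gas is in solution
- at the start none of the solid reagent is in solution

1. which of these there is most of at the end, counted by the starting material in it, midnight (side product / starting material / intermediate A / intermediate B)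
2. which of these there is most of at the end, counted by the starting material in it, dusk (side product / starting material / intermediate A / intermediate B)
3. final amount of the leader among these, as a percentage of the starting material charged, in midnight
4. final amount of the leader among these, as a percentage of the starting material charged, in dusk

By 8.00 h the birch run has put nearly all of its lost starting material into side product, while intermediate A stands at 0.9%, so the bench has two species to watch. The inverse of the remaining fraction, less its starting value, rises at 0.0695 h⁻¹ up to 2.00 h in birch and at 0.0694 h⁻¹ up to 8.00 h, which reads as a straight line. The mean slope of the two runs gives the hour at which that line brings starting material down to half its charge, close to where side product draws level with it.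

slope = 0.0684 h⁻¹

crossing time = 1/slope = 14.6 h

This crossing time is a second-order half-life. Midnight stops before it and dusk runs beyond it.

starting material in midnight = 1/(1 + time/crossing time) = 54.9%

starting material in dusk = 42.2%

side product in dusk, less the intermediate A of birch = 56.9%

The forecast, on the ground that “Starting material loss fits second order, not first”, names starting material at 54% for midnight and side product at 54% for dusk, so its dusk figure lies below this reckoning.

Midnight gives starting material at 54.4%, and dusk gives side product at 57.2%.

    starting material + partner → intermediate A (k = 0.200 L mol⁻¹ h⁻¹)
    second reagent + intermediate A → intermediate B (k = 0.460 L mol⁻¹ h⁻¹)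
    third reagent + intermediate B → target (k = 1.70 L mol⁻¹ h⁻¹)
    starting material + second reagent → side product (k = 0.350 L mol⁻¹ h⁻¹)
    gas ⇌ third reagent, rate k5*(csat - [third reagent]) (kL = 0.580 h⁻¹)
    solid reagent ⇌ partner, rate k6*(cs6 - [partner]) while solid is left; crystals form when [partner] > cs6 (solubility = 8.90 mM, k = 0.400 h⁻¹)

Midnight stopped 2.63 h short of the crossing time and dusk ran 5.40 h past it, and that difference in time is the main reason for the gap in starting material between the two flasks: dusk stands at 41.1%, against 54.4% in midnight. With the equivalents held, starting material and second reagent, which meet in the step to side product, both fall with the charge, so a neighbour of dusk at [starting material] = 0.072 M reckons to a crossing time of 36.6 h, and 20 h reckons to 64.7%. That neighbour ends led by starting material at 63.2%.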